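- Time is what this flask spends: I want to know how much of its 0.029 M of Ja has gone after 6.0 h, and the runs stop at 4.00 h.

the same everywhere: Jf 0.0348 M
- west: Ja 0.041 M; Jc 5.8 mM; Jd 2.9 mM; run made earlier
- north: Ja 0.064 M; Jc 5.8 mM; Jd 2.9 mM; run made earlier
- flask: Ja 0.029 M; Jc 5.80 mM; Jd 2.90 mM; time 6.0 h

| run | time / h | Ja / % | Jj / % |
|---|---|---|---|
| west | 0.667 | 95 | 3 |
| west | 1.33 | 87 | 11 |
| west | 2.00 | 83 | 17 |
| west | 2.50 | 78 | 24 |
| west | 3.00 | 73 | 27 |
| west | 4.00 | 65 | 34 |
| north | 0.667 | 96 | 3 |
| north | 1.33 | 93 | 9 |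
| north | 2.00 | 84 | 13 |
| north | 2.50 | 83 | 16 |
| north | 3.00 | 80 | 17 |
| north | 4.00 | 75 | 23 |

(readings scatter by 1.5 percentage points)

- solid, in amounts per volume of the solution: Jf
- at the start none of Jf is in solution
- the earlier runs do not show the pH; that part of a forecast is a guess

- part of the Ja that has reacted at 6.0 h
- pH of the solution at 6.0 h

- A first-order loss leaves the same fraction at a given time whatever the charge, so I look at the fraction left, and at 4.00 h west keeps 65% of its Ja while north keeps 75%.
- Multiplied out, west has lost 0.0143 M and north 0.0160 M, so the loss grows by a factor of 1.11 while the charge grows by 1.56.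
- I therefore treat Ja as zero order: a steady drain, read as 0.00359 M h⁻¹ in west and 0.00400 M h⁻¹ in north, with a mean of 0.00379 M h⁻¹, and each reading carries a scatter of 1.5 percentage points.
- Dividing this flask's charge of Ja by the drain gives 7.64 h, the emptying time, and the fraction left is then one minus the time over the emptying time.
- For this flask I get 21.5% left, so 78.5% reacted, but this line runs further down than west ever reached, and the runs give me no pH.
- The forecast differs from my figure, with 70% reacted and pH 7, and it calls the rate “probably limited by Jf dissolving”.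
- The flask gives 66.1% reacted and pH 7.62.

    Ja + Jg → Jb + Jj + Je (k = 178 L mol⁻¹ h⁻¹)
    Jh ⇌ Jg + Jb, settled at all times (K = 1.30 × 10⁻⁹ M)
    Jd ⇌ Jc + Jb, settled at all times (K = 5.00 × 10⁻⁹ M)
    Ja → Jk (k = 9.16 × 10⁻⁵ h⁻¹)
    Jf ⇌ Jg, rate k5*(cs5 - [Jg]) while solid is left; crystals form when [Jg] > cs5 (solubility = 24.0 mM, k = 0.271 h⁻¹)

- This flask keeps 34% of its Ja, against my 21.5%: it lost 0.00319 M h⁻¹ on average over the 6.0 h, less than my drain of 0.00379 M h⁻¹. The neighbouring flask, charged with 0.012 M of Ja and otherwise the same, has an emptying time of 3.16 h, my 7.64 h scaled down by its charge, shorter than the 6.0 h it runs, so its line reaches zero before the time is up. That neighbouring flask ends with 98.0% reacted and 1.96% of its Ja left.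

The data were computed with constants of no real substance; the scatter is artificial.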